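## Retrosynthetic overview

1. Numbering (elemane): C1=C2 vinyl and C14 methyl on quaternary C10; C5 carries C4 (oxirane with C3, formyl C15); C6 bears the isobutyrate; C7/C8 carry the cis-fused α-methylene lactone (C11=C13, C12); C9 bears OH. Enabling feature: C9(OH)–C10(C1=C2) is a homoallylic alcohol, and C6–O and C9–O flank the C5–C10 bond of the carbocycle (C5–C6–C7–C8–C9–C10). This is the imprint of two successive allylborations by one 1,2-bis(boronate) with boron on C1 and C2.
2. Late stage: C3–C4 oxirane by Sharpless epoxidation of the C4(=C3)–C15H2OH allylic alcohol, then oxidation of C15 to the aldehyde.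
3. Carbocycle, closed last: C9–C10 bond by intramolecular allylboration of the (E)-allyl boronate C2–C1=C10 onto a C9 aldehyde, released by glycol cleavage on the finished lactone.
4. C5–C6 bond: reagent-controlled intermolecular allylboration of lactone aldehyde 19 (C6) with (S)-bis(boronate) 10, made by Pt-catalysed 1,2-diboration of Z-triene 9 (propyne bromoboration, Negishi, Suzuki).
5. Lactone, closed first: indium Barbier allylation and lactonisation of bromide 14 with (R)-glyceraldehyde acetonide. Ring order: lactone, then cyclohexane; the oxirane is then added as a functional group on the finished skeleton.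

Key step: step 14

Assumption: the (S,S)-TADDOL-derived phosphonite is taken to give the (5S)-bis(boronate) 10 in step 5; if the sense of induction is the opposite, the (R,R)-ligand is used.

## Route

Step 1
Reactants: 1 2-bromoprop-2-en-1-ol
Product: 2 [(2-bromoprop-2-en-1-yl)oxy](tert-butyl)diphenylsilane
Conditions: TBDPSCl, imidazole, CH2Cl2, 0 °C → rt
Reagents that add atoms: tert-butyl(chloro)diphenylsilane, CC(C)(C)[Si](Cl)(c1ccccc1)c1ccccc1
Why: Routine silylation of a primary alcohol; TBDPS is chosen because the C15 oxygen must survive aqueous base, aqueous acetic acid and periodate before its removal in step 15.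

Step 2
Reactants: 3 propyne
Product: 5 2-[(1Z)-2-bromoprop-1-en-1-yl]-4,4,5,5-tetramethyl-1,3,2-dioxaborolane, via dibromoborane 4 (not isolated)
Conditions: BBr3, CH2Cl2, −78 °C → rt; then pinacol, −78 °C → rt
Reagents that add atoms: boron tribromide, BrB(Br)Br; pinacol, CC(C)(O)C(C)(C)O
Why: syn-Bromoboration of a terminal alkyne puts boron on the terminal carbon and bromine cis to it on the internal carbon, and immediate transesterification with pinacol fixes the (Z)-geometry that becomes the C10=C5 geometry of the triene.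

Step 3
Reactants: 5 2-[(1Z)-2-bromoprop-1-en-1-yl]-4,4,5,5-tetramethyl-1,3,2-dioxaborolane; 6 vinylmagnesium bromide
Product: 8 4,4,5,5-tetramethyl-2-[(1Z)-2-methylbuta-1,3-dien-1-yl]-1,3,2-dioxaborolane, via vinylzinc bromide 7 (not isolated)
Conditions: 6, ZnBr2, THF, 0 °C; then 5, Pd(t-Bu3P)2 (2 mol%), THF, rt
Reagents that add atoms: none
Why: Negishi coupling at the C–Br bond should proceed with retention of the alkene geometry and leave the pinacol boronate untouched, which is the known behaviour of this class of β-bromoalkenyl boronates with organozinc reagents.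

Step 4
Reactants: 8 4,4,5,5-tetramethyl-2-[(1Z)-2-methylbuta-1,3-dien-1-yl]-1,3,2-dioxaborolane; 2 [(2-bromoprop-2-en-1-yl)oxy](tert-butyl)diphenylsilane
Product: 9 tert-butyl{[(3Z)-4-methyl-2-methylidenehexa-3,5-dien-1-yl]oxy}diphenylsilane
Conditions: Pd(PPh3)4 (5 mol%), aq. K3PO4, THF, 40 °C, degassed, BHT (trace)
Reagents that add atoms: none
Why: Suzuki–Miyaura alkenyl–alkenyl coupling proceeds with retention and should give the triene in which the vinyl group and the C4 unit are cis on the C10=C5 bond.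

Step 5
Reactants: 9 tert-butyl{[(3Z)-4-methyl-2-methylidenehexa-3,5-dien-1-yl]oxy}diphenylsilane
Product: 10 (5S)-bis(boronate), tert-butyl{[(3Z,5S)-4-methyl-2-methylidene-5,6-bis(4,4,5,5-tetramethyl-1,3,2-dioxaborolan-2-yl)hex-3-en-1-yl]oxy}diphenylsilane
Conditions: Pt(dba)3 (3 mol%), (S,S)-3,5-diethylphenyl-TADDOL-PPh phosphonite (6 mol%), B2pin2 (1.05 equiv), THF, 60 °C
Reagents that add atoms: bis(pinacolato)diboron, CC1(C)OB(OC1(C)C)B1OC(C)(C)C(C)(C)O1
Why: Pt(0)-catalysed enantioselective 1,2-diboration of cis-1,3-dienes should add B–B across the terminal vinyl group because the cis substituent on C5 disfavours the s-cis conformer needed for 1,4-addition and the monosubstituted alkene is far more reactive than the 1,1-disubstituted and trisubstituted ones; the chiral catalyst sets the boron-bearing C1 stereocentre.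

Step 6
Reactants: 11 methyl acrylate; 12 {[tert-butyl(dimethyl)silyl]oxy}acetaldehyde
Product: 13 methyl 2-(2-{[tert-butyl(dimethyl)silyl]oxy}-1-hydroxyethyl)prop-2-enoate (racemic)
Conditions: DABCO (0.5 equiv), neat, rt
Reagents that add atoms: none
Why: Morita–Baylis–Hillman reaction of an acrylate with an activated α-silyloxy aldehyde; the carbinol centre is racemic and is destroyed in step 7.

Step 7
Reactants: 13 methyl 2-(2-{[tert-butyl(dimethyl)silyl]oxy}-1-hydroxyethyl)prop-2-enoate
Product: 14 methyl (2Z)-2-(bromomethyl)-4-{[tert-butyl(dimethyl)silyl]oxy}but-2-enoate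
Conditions: NBS, Me2S, CH2Cl2, 0 °C → rt
Reagents that add atoms: N-bromosuccinimide, O=C1CCC(=O)N1Br
Why: Bromination of a Baylis–Hillman alcohol through its alkoxysulfonium salt occurs with SN2′ transposition and should give the thermodynamically preferred (Z)-2-(bromomethyl)alk-2-enoate.

Step 8
Reactants: 14 methyl (2Z)-2-(bromomethyl)-4-{[tert-butyl(dimethyl)silyl]oxy}but-2-enoate; 15 (4R)-2,2-dimethyl-1,3-dioxolane-4-carbaldehyde
Product: 17 (4S,5S)-4-({[tert-butyl(dimethyl)silyl]oxy}methyl)-5-[(4R)-2,2-dimethyl-1,3-dioxolan-4-yl]-3-methylideneoxolan-2-one, via hydroxy ester 16 (not isolated)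
Conditions: In powder, THF/H2O (1:1), rt; then PPTS (cat.), CH2Cl2, rt
Reagents that add atoms: none
Why: Indium Barbier allylation at the γ-carbon through a chair transition state should give the syn C7/C8 relationship (cis lactone after acid-promoted lactonisation of the γ-hydroxy ester), and Felkin–Anh (anti) attack on the α-alkoxy aldehyde sets C8 from the (R)-dioxolane, which then serves as the masked C9 aldehyde.

Step 9
Reactants: 17 (4S,5S)-4-({[tert-butyl(dimethyl)silyl]oxy}methyl)-5-[(4R)-2,2-dimethyl-1,3-dioxolan-4-yl]-3-methylideneoxolan-2-one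
Product: 18 (4S,5S)-5-[(4R)-2,2-dimethyl-1,3-dioxolan-4-yl]-4-(hydroxymethyl)-3-methylideneoxolan-2-one
Conditions: HF·pyridine, pyridine, THF, 0 °C → rt
Reagents that add atoms: none
Why: Buffered HF·pyridine removes a primary TBS ether without touching the acetonide or the α-methylene lactone.

Step 10
Reactants: 18 (4S,5S)-5-[(4R)-2,2-dimethyl-1,3-dioxolan-4-yl]-4-(hydroxymethyl)-3-methylideneoxolan-2-one
Product: 19 (2S,3R)-2-[(4R)-2,2-dimethyl-1,3-dioxolan-4-yl]-4-methylidene-5-oxooxolane-3-carbaldehyde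
Conditions: Dess–Martin periodinane, CH2Cl2, 0 °C; filtered and used crude at once
Reagents that add atoms: none
Why: Dess–Martin oxidation under base-free conditions gives the C6 aldehyde, which is not purified because its C7–H is activated by both the formyl group and the methylene lactone.

Step 11
Reactants: 19 (2S,3R)-2-[(4R)-2,2-dimethyl-1,3-dioxolan-4-yl]-4-methylidene-5-oxooxolane-3-carbaldehyde; 10 (5S)-bis(boronate)
Product: 21 C6 carbinol carrying the (E)-allyl boronate (full name in the list), via boryl ether 20 (not isolated)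
Conditions: toluene (1 M), 4 Å MS, rt → 40 °C; then pH 7 buffer
Reagents that add atoms: none
Why: Thermal allylboration by the secondary allylic boronate through a closed chair transition state, with the cis substituent on C5 axial and the CH2Bpin group on C1 equatorial (avoiding 1,3-allylic strain), should transfer the C1 chirality to C5 and C6 (syn adduct) and give the (E)-C1=C10 allyl boronate needed in step 14; the α-substituted boronate is expected to override the modest facial bias of the aldehyde.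

Step 12
Reactants: 21 C6 carbinol carrying the (E)-allyl boronate
Product: 22 C6 isobutyrate of 21 (full name in the list)
Conditions: (i-PrCO)2O, DMAP (cat.), Et3N, CH2Cl2, 0 °C → rt
Reagents that add atoms: isobutyric anhydride, CC(C)C(=O)OC(=O)C(C)C
Why: DMAP-catalysed acylation of the only free hydroxyl installs the isobutyrate at C6 before the C9 oxygen exists, so the two ring oxygens never have to be differentiated.

Step 13
Reactants: 22 C6 isobutyrate
Product: 23 1,2-diol (full name in the list)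
Conditions: AcOH/H2O (4:1), rt
Reagents that add atoms: none
Why: Mild aqueous acid hydrolyses the terminal isopropylidene acetal, while the TBDPS ether, the isobutyrate and the pinacol allyl boronate should be stable.

Step 14
Reactants: 23 1,2-diol
Product: 26 (3aS,4R,5S,6S,7R,7aS)-5-{3-[tert-butyl(diphenyl)silyl]oxyprop-1-en-2-yl}-6-ethenyl-7-hydroxy-6-methyl-3-methylidene-2-oxooctahydro-1-benzofuran-4-yl 2-methylpropanoate, via aldehyde 24 (not isolated), via boryl ether 25 (not isolated)
Conditions: NaIO4 on wet SiO2, CH2Cl2, rt; filter; rt → 35 °C; then aq. NaHCO3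
Reagents that add atoms: none
Why: Periodate cleaves the 1,2-diol to the α-acyloxy aldehyde 24 (C9), which is trapped by the pendant γ,γ-disubstituted allyl boronate in an intramolecular allylboration: boron binds the aldehyde oxygen and C10 attacks C9 through a closed six-membered Zimmerman–Traxler array with allylic transposition, turning C1=C10 into the C1=C2 vinyl group. The closest known reaction types are the cyclisation of ω-oxo allyl boronates to 2-vinylcycloalkanols and the second stage of the tandem diboration/double allylation of 1,4-dicarbonyls, which gives cyclohexane-1,4-diols with a vinyl-bearing quaternary carbon. The carbocycle closes by 6-exo-trig attack on the carbonyl in a chair–chair, trans-decalin-like bicyclic transition state. C10 is set by the (E)-geometry of the boronate (C14 methyl axial, vinyl equatorial) and by the forming chair, in which the C5 side chain, the C6 isobutyrate and C11 are equatorial and only the lactone oxygen on C8 is axial; C9 is set by the equatorial position of C8 in the boron-containing chair, which places the new hydroxyl equatorial, trans to vinyl and cis to C14. The step needs chemoselectivity for the tethered aldehyde over the formaldehyde set free, secured by the intramolecular six-membered closure and by retention of formaldehyde as its hydrate on the wet silica, and it needs the (E)-allyl boronate, secured in step 11.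

Step 15
Reactants: 26 silyl ether
Product: 27 (3aS,4R,5S,6S,7R,7aS)-6-ethenyl-7-hydroxy-5-(3-hydroxyprop-1-en-2-yl)-6-methyl-3-methylidene-2-oxooctahydro-1-benzofuran-4-yl 2-methylpropanoate
Conditions: HF·pyridine, pyridine, THF, rt
Reagents that add atoms: none
Why: Buffered fluoride desilylation of the primary allylic TBDPS ether spares the ester, the lactone Michael acceptor and the free C9 hydroxyl.

Step 16
Reactants: 27 allylic alcohol
Product: 28 (3aS,4S,5S,6S,7R,7aS)-6-ethenyl-7-hydroxy-5-[(2S)-2-(hydroxymethyl)oxiran-2-yl]-6-methyl-3-methylidene-2-oxooctahydro-1-benzofuran-4-yl 2-methylpropanoate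
Conditions: Ti(Oi-Pr)4 (20 mol%), L-(+)-DET (24 mol%), TBHP, 4 Å MS, CH2Cl2, −20 °C
Reagents that add atoms: tert-butyl hydroperoxide, CC(C)(C)OO
Why: Sharpless asymmetric epoxidation is directed by the allylic hydroxyl to the C3=C4 alkene only (the vinyl group and the electron-poor methylene lactone are inert), and L-(+)-tartrate sets the C4 stereocentre by reagent control in the sense known for 2-substituted allylic alcohols, which give (S)-2-substituted glycidols.

Step 17
Reactants: 28 epoxy alcohol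
Product: 29 target, (3aS,4S,5S,6S,7R,7aS)-6-ethenyl-5-[(2R)-2-formyloxiran-2-yl]-7-hydroxy-6-methyl-3-methylidene-2-oxooctahydro-1-benzofuran-4-yl 2-methylpropanoate
Conditions: TEMPO (10 mol%), PhI(OAc)2, CH2Cl2, rt
Reagents that add atoms: none
Why: TEMPO/PhI(OAc)2 oxidises the primary alcohol to the aldehyde chemoselectively beside the hindered secondary C9 hydroxyl, and the fully substituted C4 cannot epimerise.

## Compound list

1 | 2-bromoprop-2-en-1-ol | C=C(Br)CO | starting material
2 | [(2-bromoprop-2-en-1-yl)oxy](tert-butyl)diphenylsilane | C=C(Br)CO[Si](c1ccccc1)(c1ccccc1)C(C)(C)C | intermediate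
3 | propyne | CC#C | starting material
4 | dibromo[(1Z)-2-bromoprop-1-en-1-yl]borane | C/C(Br)=C/B(Br)Br | intermediate
5 | 2-[(1Z)-2-bromoprop-1-en-1-yl]-4,4,5,5-tetramethyl-1,3,2-dioxaborolane | C/C(Br)=C/B1OC(C)(C)C(C)(C)O1 | intermediate
6 | vinylmagnesium bromide | C=C[Mg]Br | starting material
7 | vinylzinc bromide | C=C[Zn]Br | intermediate
8 | 4,4,5,5-tetramethyl-2-[(1Z)-2-methylbuta-1,3-dien-1-yl]-1,3,2-dioxaborolane | C=C/C(C)=C\B1OC(C)(C)C(C)(C)O1 | intermediate
9 | tert-butyl{[(3Z)-4-methyl-2-methylidenehexa-3,5-dien-1-yl]oxy}diphenylsilane | C=C/C(C)=C\C(=C)CO[Si](c1ccccc1)(c1ccccc1)C(C)(C)C | intermediate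
10 | tert-butyl{[(3Z,5S)-4-methyl-2-methylidene-5,6-bis(4,4,5,5-tetramethyl-1,3,2-dioxaborolan-2-yl)hex-3-en-1-yl]oxy}diphenylsilane | CC1(C)OB(C[C@H](B2OC(C)(C)C(C)(C)O2)/C(C)=C\C(=C)CO[Si](c2ccccc2)(c2ccccc2)C(C)(C)C)OC1(C)C | intermediate
11 | methyl acrylate | C=CC(=O)OC | starting material
12 | {[tert-butyl(dimethyl)silyl]oxy}acetaldehyde | O=CCO[Si](C)(C)C(C)(C)C | starting material
13 | methyl 2-(2-{[tert-butyl(dimethyl)silyl]oxy}-1-hydroxyethyl)prop-2-enoate (racemic) | C=C(C(=O)OC)C(O)CO[Si](C)(C)C(C)(C)C | intermediate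
14 | methyl (2Z)-2-(bromomethyl)-4-{[tert-butyl(dimethyl)silyl]oxy}but-2-enoate | COC(=O)/C(CBr)=C/CO[Si](C)(C)C(C)(C)C | intermediate
15 | (4R)-2,2-dimethyl-1,3-dioxolane-4-carbaldehyde | O=C[C@H]1COC(C)(C)O1 | starting material
16 | methyl (3S,4S)-3-({[tert-butyl(dimethyl)silyl]oxy}methyl)-4-[(4R)-2,2-dimethyl-1,3-dioxolan-4-yl]-4-hydroxy-2-methylidenebutanoate | COC(=O)C(=C)[C@@H](CO[Si](C)(C)C(C)(C)C)[C@H](O)[C@H]1COC(C)(C)O1 | intermediate
17 | (4S,5S)-4-({[tert-butyl(dimethyl)silyl]oxy}methyl)-5-[(4R)-2,2-dimethyl-1,3-dioxolan-4-yl]-3-methylideneoxolan-2-one | CC(C)(C)[Si](C)(C)OC[C@@H]1C(=C)C(=O)O[C@@H]1[C@H]1COC(C)(C)O1 | intermediate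
18 | (4S,5S)-5-[(4R)-2,2-dimethyl-1,3-dioxolan-4-yl]-4-(hydroxymethyl)-3-methylideneoxolan-2-one | OC[C@@H]1C(=C)C(=O)O[C@@H]1[C@H]1COC(C)(C)O1 | intermediate
19 | (2S,3R)-2-[(4R)-2,2-dimethyl-1,3-dioxolan-4-yl]-4-methylidene-5-oxooxolane-3-carbaldehyde | O=C[C@@H]1C(=C)C(=O)O[C@@H]1[C@H]1COC(C)(C)O1 | intermediate
20 | pinacol borate (O6–Bpin) of 21 | CC1(C)OB(C/C=C(\C)[C@@H]([C@@H](OB2OC(C)(C)C(C)(C)O2)[C@@H]2C(=C)C(=O)O[C@@H]2[C@H]2COC(C)(C)O2)C(=C)CO[Si](c2ccccc2)(c2ccccc2)C(C)(C)C)OC1(C)C | intermediate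
21 | (4S,5S)-4-[(1R,2R,3E)-2-{3-[tert-butyl(diphenyl)silyl]oxyprop-1-en-2-yl}-1-hydroxy-3-methyl-5-(4,4,5,5-tetramethyl-1,3,2-dioxaborolan-2-yl)pent-3-en-1-yl]-5-[(4R)-2,2-dimethyl-1,3-dioxolan-4-yl]-3-methylideneoxolan-2-one | CC1(C)OB(C/C=C(\C)[C@@H]([C@@H](O)[C@@H]2C(=C)C(=O)O[C@@H]2[C@H]2COC(C)(C)O2)C(=C)CO[Si](c2ccccc2)(c2ccccc2)C(C)(C)C)OC1(C)C | intermediate
22 | (1R,2R,3E)-2-{3-[tert-butyl(diphenyl)silyl]oxyprop-1-en-2-yl}-1-{(2S,3S)-2-[(4R)-2,2-dimethyl-1,3-dioxolan-4-yl]-4-methylidene-5-oxooxolan-3-yl}-3-methyl-5-(4,4,5,5-tetramethyl-1,3,2-dioxaborolan-2-yl)pent-3-en-1-yl 2-methylpropanoate | CC1(C)OB(C/C=C(\C)[C@@H]([C@@H](OC(=O)C(C)C)[C@@H]2C(=C)C(=O)O[C@@H]2[C@H]2COC(C)(C)O2)C(=C)CO[Si](c2ccccc2)(c2ccccc2)C(C)(C)C)OC1(C)C | intermediate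
23 | (1R,2R,3E)-2-{3-[tert-butyl(diphenyl)silyl]oxyprop-1-en-2-yl}-1-{(2S,3S)-2-[(1R)-1,2-dihydroxyethyl]-4-methylidene-5-oxooxolan-3-yl}-3-methyl-5-(4,4,5,5-tetramethyl-1,3,2-dioxaborolan-2-yl)pent-3-en-1-yl 2-methylpropanoate | CC1(C)OB(C/C=C(\C)[C@@H]([C@@H](OC(=O)C(C)C)[C@@H]2C(=C)C(=O)O[C@@H]2[C@H](O)CO)C(=C)CO[Si](c2ccccc2)(c2ccccc2)C(C)(C)C)OC1(C)C | intermediate
24 | (1R,2R,3E)-2-{3-[tert-butyl(diphenyl)silyl]oxyprop-1-en-2-yl}-1-[(2S,3S)-2-formyl-4-methylidene-5-oxooxolan-3-yl]-3-methyl-5-(4,4,5,5-tetramethyl-1,3,2-dioxaborolan-2-yl)pent-3-en-1-yl 2-methylpropanoate | CC1(C)OB(C/C=C(\C)[C@@H]([C@@H](OC(=O)C(C)C)[C@@H]2C(=C)C(=O)O[C@@H]2C=O)C(=C)CO[Si](c2ccccc2)(c2ccccc2)C(C)(C)C)OC1(C)C | intermediate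
25 | pinacol borate (O9–Bpin) of 26 | C=C[C@@]1(C)[C@H](C(=C)CO[Si](c2ccccc2)(c2ccccc2)C(C)(C)C)[C@@H](OC(=O)C(C)C)[C@@H]2C(=C)C(=O)O[C@@H]2[C@@H]1OB1OC(C)(C)C(C)(C)O1 | intermediate
26 | (3aS,4R,5S,6S,7R,7aS)-5-{3-[tert-butyl(diphenyl)silyl]oxyprop-1-en-2-yl}-6-ethenyl-7-hydroxy-6-methyl-3-methylidene-2-oxooctahydro-1-benzofuran-4-yl 2-methylpropanoate | C=C[C@@]1(C)[C@H](C(=C)CO[Si](c2ccccc2)(c2ccccc2)C(C)(C)C)[C@@H](OC(=O)C(C)C)[C@@H]2C(=C)C(=O)O[C@@H]2[C@@H]1O | intermediate
27 | (3aS,4R,5S,6S,7R,7aS)-6-ethenyl-7-hydroxy-5-(3-hydroxyprop-1-en-2-yl)-6-methyl-3-methylidene-2-oxooctahydro-1-benzofuran-4-yl 2-methylpropanoate | C=C[C@@]1(C)[C@H](C(=C)CO)[C@@H](OC(=O)C(C)C)[C@@H]2C(=C)C(=O)O[C@@H]2[C@@H]1O | intermediate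
28 | (3aS,4S,5S,6S,7R,7aS)-6-ethenyl-7-hydroxy-5-[(2S)-2-(hydroxymethyl)oxiran-2-yl]-6-methyl-3-methylidene-2-oxooctahydro-1-benzofuran-4-yl 2-methylpropanoate | C=C[C@@]1(C)[C@H]([C@]2(CO)CO2)[C@@H](OC(=O)C(C)C)[C@@H]2C(=C)C(=O)O[C@@H]2[C@@H]1O | intermediate
29 | (3aS,4S,5S,6S,7R,7aS)-6-ethenyl-5-[(2R)-2-formyloxiran-2-yl]-7-hydroxy-6-methyl-3-methylidene-2-oxooctahydro-1-benzofuran-4-yl 2-methylpropanoate | C=C[C@@]1(C)[C@H]([C@]2(C=O)CO2)[C@@H](OC(=O)C(C)C)[C@@H]2C(=C)C(=O)O[C@@H]2[C@@H]1O | target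

## Step count and risks

Total steps: 17. Longest linear sequence: 12 steps (steps 6–17).

**Risk 1, step 11.** The hindered α-, β- and γ-substituted pinacol allyl boronate may add so slowly that the aldehyde isomerises (the exocyclic alkene moving into conjugation with the formyl group) or eliminates the lactone carboxylate first; a mismatched facial preference of the aldehyde could also erode the diastereoselectivity. The fallback masks the methylene lactone as its thiol adduct, which removes the vinylogous acidity of C7–H. It sets out from 18: conjugate addition of thiophenol (PhSH, cat. Et3N) should give the sulfide alcohol F1, and Dess–Martin oxidation the sulfide aldehyde F2. Allylboration with 10 as in step 11 should give the sulfide carbinol F3, acylation as in step 12 the sulfide isobutyrate F4, and aqueous acetic acid the sulfide diol F5. Excess NaIO4 then cleaves the glycol, triggers the ring closure and oxidises sulfur, giving the sulfoxide cyclohexanol F6. Warming F6 in toluene with NaHCO3 eliminates benzenesulfenic acid and returns to the route at 26.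

**Risk 2, step 14.** The allyl boronate may be intercepted by the formaldehyde liberated in the glycol cleavage, hydration of the α-acyloxy aldehyde may retard the closure, or a boat or cis-fused transition state may leak to the C9/C10 diastereomer. The fallback separates the cleavage from the C–C bond formation with a boron group that is inert until activated. It sets out from 23: KHF2 in aqueous methanol should convert the pinacol boronate into the potassium trifluoroborate diol F7. NaIO4 in aqueous acetone then gives the trifluoroborate aldehyde F8, which is extracted free of formaldehyde. BF3·OEt2 in CH2Cl2 at −78 °C releases the allyldifluoroborane, which should close the ring through the same chair transition state; aqueous work-up returns to the route at 26.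

**Risk 3, step 5.** The Pt catalyst may lose site selectivity on the triene (addition at the 1,1-disubstituted alkene, or 1,4- or 1,6-addition), give poor enantiofacial selectivity on a 3,4-disubstituted diene, or the Z-triene may undergo 6π-electrocyclisation on heating. The fallback uses a metal-free, diol-catalysed diboration that runs at room temperature, adds only to monosubstituted alkenes in a concerted syn sense and so has no 1,4-channel. It sets out from 9: B2(neop)2, a chiral glycal-derived trans-1,2-diol catalyst (TBS-DHG, 10 mol%) and DBU in THF at rt should give the bis(neopentyl glycolato) boronate F9. Transesterification with pinacol returns to the route at 10.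

## Further compounds

F1 | step 11 | (4S,5S)-5-[(4R)-2,2-dimethyl-1,3-dioxolan-4-yl]-4-(hydroxymethyl)-3-[(phenylsulfanyl)methyl]oxolan-2-one (C3 epimers) | OC[C@@H]1C(CSc2ccccc2)C(=O)O[C@@H]1[C@H]1COC(C)(C)O1
F2 | step 11 | (2S,3R)-2-[(4R)-2,2-dimethyl-1,3-dioxolan-4-yl]-5-oxo-4-[(phenylsulfanyl)methyl]oxolane-3-carbaldehyde (C4 epimers) | O=C[C@@H]1C(CSc2ccccc2)C(=O)O[C@@H]1[C@H]1COC(C)(C)O1
F3 | step 11 | sulfide analogue of 21 (PhSCH2 on the lactone α-carbon in place of the methylidene group) | CC1(C)OB(C/C=C(\C)[C@@H]([C@@H](O)[C@@H]2C(CSc3ccccc3)C(=O)O[C@@H]2[C@H]2COC(C)(C)O2)C(=C)CO[Si](c2ccccc2)(c2ccccc2)C(C)(C)C)OC1(C)C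
F4 | step 11 | sulfide analogue of 22 | CC1(C)OB(C/C=C(\C)[C@@H]([C@@H](OC(=O)C(C)C)[C@@H]2C(CSc3ccccc3)C(=O)O[C@@H]2[C@H]2COC(C)(C)O2)C(=C)CO[Si](c2ccccc2)(c2ccccc2)C(C)(C)C)OC1(C)C
F5 | step 11 | sulfide analogue of 23 | CC1(C)OB(C/C=C(\C)[C@@H]([C@@H](OC(=O)C(C)C)[C@@H]2C(CSc3ccccc3)C(=O)O[C@@H]2[C@H](O)CO)C(=C)CO[Si](c2ccccc2)(c2ccccc2)C(C)(C)C)OC1(C)C
F6 | step 11 | sulfoxide analogue of 26 (PhS(O)CH2 on the lactone α-carbon) | C=C[C@@]1(C)[C@H](C(=C)CO[Si](c2ccccc2)(c2ccccc2)C(C)(C)C)[C@@H](OC(=O)C(C)C)[C@@H]2C(CS(=O)c3ccccc3)C(=O)O[C@@H]2[C@@H]1O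
F7 | step 14 | potassium trifluoroborate analogue of 23 | [K+].F[B-](F)(F)C/C=C(\C)[C@@H]([C@@H](OC(=O)C(C)C)[C@@H]1C(=C)C(=O)O[C@@H]1[C@H](O)CO)C(=C)CO[Si](c1ccccc1)(c1ccccc1)C(C)(C)C
F8 | step 14 | potassium trifluoroborate analogue of 24 | [K+].F[B-](F)(F)C/C=C(\C)[C@@H]([C@@H](OC(=O)C(C)C)[C@@H]1C(=C)C(=O)O[C@@H]1C=O)C(=C)CO[Si](c1ccccc1)(c1ccccc1)C(C)(C)C
F9 | step 5 | tert-butyl{[(3Z,5S)-5,6-bis(5,5-dimethyl-1,3,2-dioxaborinan-2-yl)-4-methyl-2-methylidenehex-3-en-1-yl]oxy}diphenylsilane | CC1(C)COB(OC1)C[C@H](B1OCC(C)(C)CO1)/C(C)=C\C(=C)CO[Si](c1ccccc1)(c1ccccc1)C(C)(C)C
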